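**Plan**
- Retrosynthetic cuts, in order: C4–C4a (aryl–acyl bond of ring C), O1–C2 (benzylic aryl ether), C6–geranyl, and C2–C3 (acetate Claisen bond of the three-carbon bridge).
- Enabling feature: once C4–C4a is cut, ring A is a 4-geranyl-3,5-dioxygenated phenyl ether. Its two carbons ortho to the ether oxygen (future C4a and C8) are equivalent about the axis C6···C8a–O1, so iodination and acylation at either one can only give the 6-geranyl isomer.
- Forward: rings A and B are bought as arenes. Ring A phenol: phloroglucinol, directed metalation/geranylation between two OMOM groups, mono-iodination. Ring B piece: protocatechuate, β-keto Weinreb amide, asymmetric transfer hydrogenation.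
- The two pieces are joined by Mitsunobu etherification. Ring C, the only ring made, is closed last by iodine–lithium exchange and intramolecular Weinreb acylation without acid; global MOM removal ends the route.
- Stereochemistry: the single stereocenter C2 (S) comes from the catalyst-controlled reduction to an (R)-carbinol and its SN2 inversion. The E alkene is bought with geranyl bromide.

Key step: step 10

Remark on the chemistry: the facial sense of the transfer hydrogenation in step 8 is assumed to follow that of simple aryl alkyl ketones with the same catalyst, i.e. the (R,R)-diamine complex gives the (R)-benzylic alcohol.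

**Step 1**
Reactants: 1 phloroglucinol
Product: 2 3,5-bis(methoxymethoxy)phenol
Conditions: MOMCl (2.0 equiv), i-Pr2NEt, DMF, 0 °C → rt; chromatography
Reagents that add atoms: chloromethyl methyl ether (MOMCl), COCCl
Why: Williamson-type O-alkylation of the phenol with an α-chloro ether; with two equivalents the bis-ether should be the main member of a statistical set, from which it is separated while the mono-ether is recycled.

**Step 2**
Reactants: 2 3,5-bis(methoxymethoxy)phenol
Product: 3 [3,5-bis(methoxymethoxy)phenoxy]tri(propan-2-yl)silane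
Conditions: i-Pr3SiCl, imidazole, DMF, rt
Reagents that add atoms: chlorotri(propan-2-yl)silane (TIPSCl), CC(C)[Si](Cl)(C(C)C)C(C)C
Why: Imidazole-promoted O-silylation of the remaining phenol; the bulky, non-coordinating silyl ether survives n-BuLi and keeps metalation away from its own ortho positions.

**Step 3**
Reactants: 3 [3,5-bis(methoxymethoxy)phenoxy]tri(propan-2-yl)silane; 4 geranyl bromide
Product: 6 {4-[(2E)-3,7-dimethylocta-2,6-dien-1-yl]-3,5-bis(methoxymethoxy)phenoxy}tri(propan-2-yl)silane, via aryllithium 5 (not isolated)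
Conditions: n-BuLi, THF, 0 °C; then CuI (10 mol %), 4, −78 °C → rt
Reagents that add atoms: none
Why: Directed ortho-metalation takes place at the one carbon flanked by two OMOM groups, and copper-catalysed SN2 allylation of aryllithium 5 with the primary allylic bromide attaches the geranyl chain with its E alkene unchanged.

**Step 4**
Reactants: 6 {4-[(2E)-3,7-dimethylocta-2,6-dien-1-yl]-3,5-bis(methoxymethoxy)phenoxy}tri(propan-2-yl)silane
Product: 7 4-[(2E)-3,7-dimethylocta-2,6-dien-1-yl]-3,5-bis(methoxymethoxy)phenol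
Conditions: n-Bu4NF, THF, 0 °C; aq. NH4Cl
Reagents that add atoms: none
Why: Fluoride-induced cleavage of the aryl silyl ether frees only the phenol para to the geranyl group and leaves the MOM acetals untouched.

**Step 5**
Reactants: 7 4-[(2E)-3,7-dimethylocta-2,6-dien-1-yl]-3,5-bis(methoxymethoxy)phenol
Product: 8 4-[(2E)-3,7-dimethylocta-2,6-dien-1-yl]-2-iodo-3,5-bis(methoxymethoxy)phenol
Conditions: N-iodosuccinimide (1.0 equiv, slow addition), CH2Cl2, −40 → 0 °C, dark
Reagents that add atoms: N-iodosuccinimide (NIS), O=C1CCC(=O)N1I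
Why: Electrophilic aromatic iodination ortho to the free hydroxyl of a phloroglucinol-type ring should outrun attack on the trisubstituted alkenes, and because the two ortho carbons of 7 are equivalent only one mono-iodide is possible, one equivalent of reagent limiting di-iodination.

**Step 6**
Reactants: 9 methyl 3,4-dihydroxybenzoate
Product: 10 methyl 3,4-bis(methoxymethoxy)benzoate
Conditions: MOMCl (2.5 equiv), i-Pr2NEt, CH2Cl2, 0 °C → rt
Reagents that add atoms: chloromethyl methyl ether (MOMCl), COCCl
Why: Williamson-type O-alkylation of both catechol hydroxyls gives acetals that tolerate enolates, hydride transfer and organolithium reagents.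

**Step 7**
Reactants: 10 methyl 3,4-bis(methoxymethoxy)benzoate; 11 N-methoxy-N-methylacetamide
Product: 13 3-[3,4-bis(methoxymethoxy)phenyl]-N-methoxy-N-methyl-3-oxopropanamide, via lithium amide enolate 12 (not isolated)
Conditions: LiN(SiMe3)2 (2.2 equiv), THF, −78 → 0 °C; aq. NH4Cl
Reagents that add atoms: none
Why: Crossed Claisen condensation of the preformed amide enolate 12 with the aryl ester; the β-keto amide is deprotonated as it forms, which drives the reaction and prevents a second addition.

**Step 8**
Reactants: 13 3-[3,4-bis(methoxymethoxy)phenyl]-N-methoxy-N-methyl-3-oxopropanamide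
Product: 14 (3R)-3-[3,4-bis(methoxymethoxy)phenyl]-3-hydroxy-N-methoxy-N-methylpropanamide
Conditions: RuCl[(R,R)-TsDPEN](p-cymene) (1 mol %), HCO2H/Et3N (5:2), EtOAc, 35 °C
Reagents that add atoms: none
Why: Noyori–Ikariya asymmetric transfer hydrogenation of the aryl ketone, in which the (R,R)-diamine complex delivers hydride to the face that gives the (R)-benzylic alcohol, as with other aryl alkyl ketones, while the amide is inert.

**Step 9**
Reactants: 8 4-[(2E)-3,7-dimethylocta-2,6-dien-1-yl]-2-iodo-3,5-bis(methoxymethoxy)phenol; 14 (3R)-3-[3,4-bis(methoxymethoxy)phenyl]-3-hydroxy-N-methoxy-N-methylpropanamide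
Product: 15 (3S)-3-[3,4-bis(methoxymethoxy)phenyl]-3-{4-[(2E)-3,7-dimethylocta-2,6-dien-1-yl]-2-iodo-3,5-bis(methoxymethoxy)phenoxy}-N-methoxy-N-methylpropanamide
Conditions: PPh3, DIAD, toluene, −20 °C → rt (14 added last)
Reagents that add atoms: none
Why: Mitsunobu etherification: the alkoxyphosphonium ion formed from 14 is displaced by the phenoxide of the acidic iodophenol 8 in an SN2 step, so the (R)-carbinol is inverted to the (S)-aryl ether that becomes C2, toluene and low temperature disfavouring ionisation and elimination.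

**Step 10**
Reactants: 15 (3S)-3-[3,4-bis(methoxymethoxy)phenyl]-3-{4-[(2E)-3,7-dimethylocta-2,6-dien-1-yl]-2-iodo-3,5-bis(methoxymethoxy)phenoxy}-N-methoxy-N-methylpropanamide
Product: 18 (2S)-2-[3,4-bis(methoxymethoxy)phenyl]-6-[(2E)-3,7-dimethylocta-2,6-dien-1-yl]-5,7-bis(methoxymethoxy)-2,3-dihydro-4H-chromen-4-one, via aryllithium 16 (not isolated), via lithium hemiaminal chelate 17 (not isolated)
Conditions: t-BuLi (2.1 equiv), THF, −100 → −78 °C; then sat. aq. NH4Cl, −78 °C → rt
Reagents that add atoms: none
Why: Iodine–lithium exchange at the only C–I bond gives aryllithium 16, chelated by the neighbouring OMOM and ether oxygens, which adds at once to the tethered Weinreb amide to give the lithium N-methoxy hemiaminal chelate 17 that releases the ketone only on quench (Parham cyclization; closest known type: anionic cycloacylation of ortho-halo aryl ethers carrying a tethered amide or carboxylate to chroman-4-ones and related benzo-fused ketones). Ring C closes in the 6-exo-trig mode on the amide carbonyl. No new stereocenter is formed, and C2 is carried through unchanged because the medium is not acidic (no ionisation of the benzylic aryl ether, no cation–olefin chemistry of the geranyl chain) and no enolisable ketone exists before the quench (no retro-oxa-Michael opening). The step needs geranyl at C6 and not C8, and the substrate secures it: in phenol 7 the two carbons ortho to oxygen are equivalent about the axis through C1 and C4, so the carbon that was iodinated becomes C4a whichever it was and the geranyl carbon is C6 by necessity. It also needs exchange and closure to outrun deprotonation α to the amide (which would expel the phenoxide by E1cB) and attack of t-BuLi on the amide, which the very fast exchange of a di-ortho-oxygenated aryl iodide at −100 °C and the six-membered transition state should provide.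

**Step 11**
Reactants: 18 (2S)-2-[3,4-bis(methoxymethoxy)phenyl]-6-[(2E)-3,7-dimethylocta-2,6-dien-1-yl]-5,7-bis(methoxymethoxy)-2,3-dihydro-4H-chromen-4-one
Product: 19 nymphaeol A
Conditions: HCl (3 M aq.), MeOH/THF, 40 °C, stopped at full conversion
Reagents that add atoms: none
Why: Acid-catalysed acetal exchange with methanol removes all four MOM groups as dimethoxymethane; C2 should not epimerise because ring opening of a flavanone needs base, and the geranyl alkenes should tolerate brief exposure to dilute acid at moderate temperature.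

**Compound list**
1 | phloroglucinol (benzene-1,3,5-triol) | Oc1cc(O)cc(O)c1 | starting material
2 | 3,5-bis(methoxymethoxy)phenol | COCOc1cc(O)cc(OCOC)c1 | intermediate
3 | [3,5-bis(methoxymethoxy)phenoxy]tri(propan-2-yl)silane | COCOc1cc(OCOC)cc(O[Si](C(C)C)(C(C)C)C(C)C)c1 | intermediate
4 | geranyl bromide, (2E)-1-bromo-3,7-dimethylocta-2,6-diene | CC(C)=CCC/C(C)=C/CBr | starting material
5 | {2,6-bis(methoxymethoxy)-4-[tri(propan-2-yl)silyloxy]phenyl}lithium | [Li]c1c(OCOC)cc(O[Si](C(C)C)(C(C)C)C(C)C)cc1OCOC | intermediate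
6 | {4-[(2E)-3,7-dimethylocta-2,6-dien-1-yl]-3,5-bis(methoxymethoxy)phenoxy}tri(propan-2-yl)silane | COCOc1cc(O[Si](C(C)C)(C(C)C)C(C)C)cc(OCOC)c1C/C=C(\C)CCC=C(C)C | intermediate
7 | 4-[(2E)-3,7-dimethylocta-2,6-dien-1-yl]-3,5-bis(methoxymethoxy)phenol | COCOc1cc(O)cc(OCOC)c1C/C=C(\C)CCC=C(C)C | intermediate
8 | 4-[(2E)-3,7-dimethylocta-2,6-dien-1-yl]-2-iodo-3,5-bis(methoxymethoxy)phenol | COCOc1cc(O)c(I)c(OCOC)c1C/C=C(\C)CCC=C(C)C | intermediate
9 | methyl 3,4-dihydroxybenzoate | COC(=O)c1ccc(O)c(O)c1 | starting material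
10 | methyl 3,4-bis(methoxymethoxy)benzoate | COCOc1ccc(C(=O)OC)cc1OCOC | intermediate
11 | N-methoxy-N-methylacetamide | CC(=O)N(C)OC | starting material
12 | lithium 1-[methoxy(methyl)amino]ethenolate (lithium enolate of 11) | C=C(O[Li])N(C)OC | intermediate
13 | 3-[3,4-bis(methoxymethoxy)phenyl]-N-methoxy-N-methyl-3-oxopropanamide | COCOc1ccc(C(=O)CC(=O)N(C)OC)cc1OCOC | intermediate
14 | (3R)-3-[3,4-bis(methoxymethoxy)phenyl]-3-hydroxy-N-methoxy-N-methylpropanamide | O[C@H](CC(=O)N(C)OC)c1ccc(OCOC)c(OCOC)c1 | intermediate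
15 | (3S)-3-[3,4-bis(methoxymethoxy)phenyl]-3-{4-[(2E)-3,7-dimethylocta-2,6-dien-1-yl]-2-iodo-3,5-bis(methoxymethoxy)phenoxy}-N-methoxy-N-methylpropanamide | COCOc1cc(O[C@@H](CC(=O)N(C)OC)c2ccc(OCOC)c(OCOC)c2)c(I)c(OCOC)c1C/C=C(\C)CCC=C(C)C | intermediate
16 | aryllithium from 15 (lithium in place of iodine, ortho to the ether oxygen) | COCOc1cc(O[C@@H](CC(=O)N(C)OC)c2ccc(OCOC)c(OCOC)c2)c([Li])c(OCOC)c1C/C=C(\C)CCC=C(C)C | intermediate
17 | lithium (2S)-2-[3,4-bis(methoxymethoxy)phenyl]-6-geranyl-4-[methoxy(methyl)amino]-5,7-bis(methoxymethoxy)chroman-4-olate (C4 configuration undefined) | COCOc1cc2c(c(OCOC)c1C/C=C(\C)CCC=C(C)C)C(O[Li])(N(C)OC)C[C@@H](c1ccc(OCOC)c(OCOC)c1)O2 | intermediate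
18 | (2S)-2-[3,4-bis(methoxymethoxy)phenyl]-6-[(2E)-3,7-dimethylocta-2,6-dien-1-yl]-5,7-bis(methoxymethoxy)-2,3-dihydro-4H-chromen-4-one | COCOc1cc2c(c(OCOC)c1C/C=C(\C)CCC=C(C)C)C(=O)C[C@@H](c1ccc(OCOC)c(OCOC)c1)O2 | intermediate
19 | nymphaeol A, (2S)-2-(3,4-dihydroxyphenyl)-6-[(2E)-3,7-dimethylocta-2,6-dien-1-yl]-5,7-dihydroxy-2,3-dihydro-4H-chromen-4-one | CC(C)=CCC/C(C)=C/Cc1c(O)cc2c(c1O)C(=O)C[C@@H](c1ccc(O)c(O)c1)O2 | target

**Step count**
Total steps: 11. Longest linear sequence: 8 steps (steps 1–5, 9, 10, 11, from phloroglucinol).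

**Steps most likely to fail**

Step 9. The alkoxyphosphonium ion may ionise to a benzylic cation stabilised by the para OMOM group, which would erode the enantiopurity, and the β-hydroxy amide may be dehydrated toward the cinnamoyl amide. The fallback sets out from phenol 8 and comes back at 15. It makes the C–O bond by catalyst-controlled allylic substitution, so no carbinol is activated and no acidic α-methylene is present at that stage.
- Commercial methyl caffeate (methyl (2E)-3-(3,4-dihydroxyphenyl)prop-2-enoate) is protected with MOMCl/i-Pr2NEt to methyl (2E)-3-[3,4-bis(methoxymethoxy)phenyl]prop-2-enoate F1.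
- Reduction with i-Bu2AlH gives the allylic alcohol F2, and methyl chloroformate/pyridine gives the methyl carbonate F3.
- Phenol 8 is converted with LiOt-Bu into its lithium phenoxide F4 and allylated with F3 under [Ir(cod)Cl]2 and a BINOL-derived N,N-bis(1-phenylethyl)phosphoramidite in THF. Attack at the aryl-substituted allyl terminus should give the branched (S)-allyl aryl ether F5, the ligand enantiomer that leads to (S) being used.
- 9-BBN adds to the terminal vinyl group only (B-alkyl-9-borabicyclo[3.3.1]nonane F6, not isolated), and NaBO3 oxidation gives the primary alcohol F7.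
- TEMPO/PhI(OAc)2 in aqueous MeCN gives the acid F8, and EDC coupling with MeNHOMe·HCl returns Weinreb amide 15.

Step 10. A carbanion may take a proton from the methylene α to the amide, after which the phenoxide is lost by E1cB; t-BuLi may also attack the amide carbonyl or cleave its N–OMe group before exchange is complete. The fallback sets out from 15 and comes back at 18. It closes the same C4–C4a bond with a non-basic organochromium reagent at the alcohol oxidation level.
- i-Bu2AlH (THF, −78 °C) reduces the Weinreb amide to the aldehyde F9.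
- CrCl2 with catalytic NiCl2 in DMF (Nozaki–Hiyama–Kishi reaction) inserts into the C–I bond and the arylchromium adds to the aldehyde, giving the flavan-4-ol F10 as a mixture of C4 epimers.
- Dess–Martin periodinane oxidises F10 to 18.

Step 11. During the time needed to cleave four acetals, the geranyl alkenes may be protonated and captured by the neighbouring C5 or C7 hydroxyl (chroman formation) or by the solvent. The fallback sets out from 18 and comes back at 19. It exchanges the protecting groups without free Brønsted acid.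
- Me3SiOTf/2,2'-bipyridyl (MeCN, 0 °C) converts the four aryl MOM ethers, by way of bipyridinium intermediates, into the tetrakis(trimethylsilyl) ether F11.
- The aryl silyl ethers are hydrolysed with water/THF at rt to 19.

**Further compounds**
F1 | step 9 | methyl (2E)-3-[3,4-bis(methoxymethoxy)phenyl]prop-2-enoate | COCOc1ccc(/C=C/C(=O)OC)cc1OCOC
F2 | step 9 | (2E)-3-[3,4-bis(methoxymethoxy)phenyl]prop-2-en-1-ol | COCOc1ccc(/C=C/CO)cc1OCOC
F3 | step 9 | (2E)-3-[3,4-bis(methoxymethoxy)phenyl]prop-2-en-1-yl methyl carbonate | COCOc1ccc(/C=C/COC(=O)OC)cc1OCOC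
F4 | step 9 | lithium 4-[(2E)-3,7-dimethylocta-2,6-dien-1-yl]-2-iodo-3,5-bis(methoxymethoxy)phenoxide | COCOc1cc(O[Li])c(I)c(OCOC)c1C/C=C(\C)CCC=C(C)C
F5 | step 9 | 1-{[(1S)-1-[3,4-bis(methoxymethoxy)phenyl]prop-2-en-1-yl]oxy}-4-[(2E)-3,7-dimethylocta-2,6-dien-1-yl]-2-iodo-3,5-bis(methoxymethoxy)benzene | COCOc1cc(O[C@@H](C=C)c2ccc(OCOC)c(OCOC)c2)c(I)c(OCOC)c1C/C=C(\C)CCC=C(C)C
F6 | step 9 | 9-{(3S)-3-[3,4-bis(methoxymethoxy)phenyl]-3-(aryloxy)propyl}-9-borabicyclo[3.3.1]nonane (aryloxy as in F5) | COCOc1cc(O[C@@H](CCB2C3CCCC2CCC3)c2ccc(OCOC)c(OCOC)c2)c(I)c(OCOC)c1C/C=C(\C)CCC=C(C)C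
F7 | step 9 | (3S)-3-[3,4-bis(methoxymethoxy)phenyl]-3-{4-[(2E)-3,7-dimethylocta-2,6-dien-1-yl]-2-iodo-3,5-bis(methoxymethoxy)phenoxy}propan-1-ol | COCOc1cc(O[C@@H](CCO)c2ccc(OCOC)c(OCOC)c2)c(I)c(OCOC)c1C/C=C(\C)CCC=C(C)C
F8 | step 9 | (3S)-3-[3,4-bis(methoxymethoxy)phenyl]-3-{4-[(2E)-3,7-dimethylocta-2,6-dien-1-yl]-2-iodo-3,5-bis(methoxymethoxy)phenoxy}propanoic acid | COCOc1cc(O[C@@H](CC(=O)O)c2ccc(OCOC)c(OCOC)c2)c(I)c(OCOC)c1C/C=C(\C)CCC=C(C)C
F9 | step 10 | (3S)-3-[3,4-bis(methoxymethoxy)phenyl]-3-{4-[(2E)-3,7-dimethylocta-2,6-dien-1-yl]-2-iodo-3,5-bis(methoxymethoxy)phenoxy}propanal | COCOc1cc(O[C@@H](CC=O)c2ccc(OCOC)c(OCOC)c2)c(I)c(OCOC)c1C/C=C(\C)CCC=C(C)C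
F10 | step 10 | (2S)-2-[3,4-bis(methoxymethoxy)phenyl]-6-[(2E)-3,7-dimethylocta-2,6-dien-1-yl]-5,7-bis(methoxymethoxy)-3,4-dihydro-2H-chromen-4-ol (both C4 epimers) | COCOc1cc2c(c(OCOC)c1C/C=C(\C)CCC=C(C)C)C(O)C[C@@H](c1ccc(OCOC)c(OCOC)c1)O2
F11 | step 11 | (2S)-2-[3,4-bis(trimethylsilyloxy)phenyl]-6-[(2E)-3,7-dimethylocta-2,6-dien-1-yl]-5,7-bis(trimethylsilyloxy)-2,3-dihydro-4H-chromen-4-one | CC(C)=CCC/C(C)=C/Cc1c(O[Si](C)(C)C)cc2c(c1O[Si](C)(C)C)C(=O)C[C@@H](c1ccc(O[Si](C)(C)C)c(O[Si](C)(C)C)c1)O2
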